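The target is cut at C7=C8 into commercial β-apo-8'-carotenal and a C10 hydroxy ring unit; oleic acid is attached last. The ring synthesis rests on one feature of the six-membered end ring (carotenoid numbering): C3, which carries oxygen, and C6, which carries C7, are 1,4-related, while C1 bears both methyls and C2 none. An O–C7(=O) lactone can therefore bridge C3 and C6, and the ring falls apart into 4-methyl-2-pyranone and isobutene. One enantioselective inverse-demand Diels–Alder reaction forms C2–C3 and C1–C6, closes the carbocycle and sets C3. Its precursor is simply the flat pyranone plus the gaseous alkene.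

Key step: step 3

Remark on numbering: carotenoid numbering of the hydroxylated end group is used throughout (C1 = CMe2, C2 = CH2, C3 = C–O, C4 = CH2, C5 = C–CH3, C6 = ring carbon bearing C7, C7=C8 = first chain alkene).
Remark on descriptors: the C3 centre is carried unchanged from 5 to 15; its descriptor is S while the alkene is at C4=C5 (5, 6) and R once the alkene is at C5=C6, because only the CIP ranking of the two ring branches changes.
Remark on the catalyst: which antipode of the step 3 catalyst gives (1S,4R)-5 cannot be predicted safely; it is assumed to be settled by correlation of 13 with natural (3R)-β-cryptoxanthin, both prolinol antipodes being commercial.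
Remark on the precursor: the pyranone carries no extra chelating group at its C3, since that carbon becomes C6 and any such group would cost steps to remove.

Step 1
Reactants: 1 ethyl 3-methylbut-2-enoate
Product: 2 ethyl (2Z)-3-methyl-5-oxopent-2-enoate
Conditions: HCO2Et (1.5 equiv), KOEt (1.1 equiv, alcohol-free), Et2O, 0 °C → rt; cold aq. AcOH
Reagents that add atoms: ethyl formate, CCOC=O
Why: Vinylogous Claisen condensation, in which the reversibly formed dienolate of 1 is formylated at the γ-methyl because only the γ-product can form a fully conjugated enolate salt that drives the equilibrium (2 is obtained together with its E isomer and its enol form, all of which converge in step 2).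

Step 2
Reactants: 2 ethyl (2Z)-3-methyl-5-oxopent-2-enoate
Product: 3 4-methyl-2H-pyran-2-one
Conditions: conc. H2SO4 (cat.), AcOH, 80 °C; vacuum distillation
Reagents that add atoms: none
Why: Acid-catalysed enol lactonisation, in which enolisation and alkene equilibration place the enol oxygen cis to the ester and ring closure with loss of ethanol gives the conjugated pyranone.

Step 3
Reactants: 3 4-methyl-2H-pyran-2-one; 4 2-methylpropene (isobutene)
Product: 5 (1S,4R)-5,8,8-trimethyl-2-oxabicyclo[2.2.2]oct-5-en-3-one
Conditions: oxazaborolidine from α,α-diphenylprolinol and o-tolylboroxine (20 mol %; enantiomer giving (1S,4R)-5), AlBr3 (16 mol %), 2,6-di-tert-butyl-4-methylpyridine (5 mol %), 4 (10 equiv), CH2Cl2, −78 → −20 °C; Et3N quench; work-up below 25 °C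
Reagents that add atoms: none
Why: Proposed new method: the aprotic cationic boron Lewis acid binds the lactone carbonyl of 3 and lowers the LUMO of the cyclic dienoate, so that the CH2 end of 4 attacks the ring carbon next to oxygen (C3) while the carbon that takes on tertiary cation character closes onto the carbon α to the carbonyl (C6) in a concerted but asynchronous, suprafacial inverse-electron-demand [4+2] cycloaddition. The nearest established chemistry is the cycloaddition of 2-pyranones with enol ethers and similar electron-rich alkenes under Lewis acid catalysis or high pressure, which gives isolable bridged lactones and is enantioselective only when a chelating 3-acyl group is present, together with oxazaborolidinium-catalysed Diels–Alder reactions of one-point-binding unsaturated esters and lactones; a non-activated alkene and a non-chelating pyranone go beyond both. The carbocycle C1–C6 is closed by intermolecular [4+2] addition across the diene termini through a six-membered transition state, and the second ring of the bicycle needs no closure of its own because the O–C7(=O) unit already links C3 and C6 and simply becomes the bridge. The two new stereocentres C3 and C6 are set together by the face of the flat pyranone that the alkene approaches, the other face being covered by an aryl group of the bound catalyst, so that catalyst control alone fixes the absolute configuration and C6 is erased in step 4. The step needs regioselectivity, which the substrate secures by polarity (nucleophilic CH2 to the δ-carbon of the activated dienoate, cation-stabilising CMe2 to the α-carbon) and by the 4-methyl group that shields the competing β-position, whereas endo/exo selectivity does not arise since each alkene carbon carries two identical groups. The hindered pyridine and the proton-free activator keep isobutene from cationic oligomerisation, and the low temperature keeps 5 from losing CO2 by retro-[4+2] reaction.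

Step 4
Reactants: 5 (1S,4R)-5,8,8-trimethyl-2-oxabicyclo[2.2.2]oct-5-en-3-one
Product: 7 methyl (4R)-4-hydroxy-2,6,6-trimethylcyclohex-1-ene-1-carboxylate, via non-conjugated hydroxy ester 6 (not isolated)
Conditions: NaOMe (1.2 equiv), MeOH, 0 °C → rt; AcOH quench
Reagents that add atoms: sodium methoxide, [Na+].[O-]C
Why: Methanolysis of the bridged lactone followed by base-mediated alkene isomerisation, in which the C6–H of 6 (now allylic and α to the ester) is removed reversibly and the dienolate is reprotonated at C4 to give the conjugated tetrasubstituted alkene, so that C6 ceases to be a stereocentre while C3, which is never deprotonated, keeps its configuration.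

Step 5
Reactants: 7 methyl (4R)-4-hydroxy-2,6,6-trimethylcyclohex-1-ene-1-carboxylate
Product: 8 (1R)-4-(hydroxymethyl)-3,5,5-trimethylcyclohex-3-en-1-ol
Conditions: LiAlH4 (2 equiv), Et2O, 0 °C → rt; H2O/aq. NaOH work-up
Reagents that add atoms: none
Why: Hydride 1,2-reduction of the hindered, twisted conjugated ester to the primary allylic alcohol, with the C3 alkoxide as an inert spectator and no bond to the stereocentre touched.

Step 6
Reactants: 8 (1R)-4-(hydroxymethyl)-3,5,5-trimethylcyclohex-3-en-1-ol
Product: 9 {[(4R)-4-hydroxy-2,6,6-trimethylcyclohex-1-en-1-yl]methyl}triphenylphosphonium bromide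
Conditions: PPh3·HBr (1.05 equiv), MeOH, rt, dark
Reagents that add atoms: triphenylphosphine hydrobromide, [PH+](c1ccccc1)(c1ccccc1)c1ccccc1.[Br-]
Why: Acid-mediated allylic substitution (phosphonium salt formation), in which only the primary allylic alcohol ionises to the stabilised allyl cation that PPh3 captures at its unhindered primary end, while the secondary C3 alcohol is not allylic and stays intact.

Step 7
Reactants: 9 {[(4R)-4-hydroxy-2,6,6-trimethylcyclohex-1-en-1-yl]methyl}triphenylphosphonium bromide; 10 β-apo-8'-carotenal
Product: 13 (3R)-β-cryptoxanthin, via phosphorus ylide 11 (not isolated), via 7Z isomer 12 (not isolated)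
Conditions: 9 (1.2 equiv), NaOMe (1.3 equiv), MeOH/CH2Cl2, 0 °C → rt, Ar, dark; then I2 (1 mol %), hexane/CH2Cl2, daylight, rt; crystallisation
Reagents that add atoms: none
Why: Wittig olefination of the semi-stabilised allylic ylide with the non-enolisable polyenal forms C7=C8 as an E/Z mixture, and iodine-atom-catalysed equilibration then converts the strained 7Z isomer into the thermodynamically preferred all-E polyene, the free hydroxyl being tolerated under methoxide conditions.

Step 8
Reactants: 13 (3R)-β-cryptoxanthin; 14 oleic acid
Product: 15 (3R)-β,β-caroten-3-yl (9Z)-octadec-9-enoate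
Conditions: 14 (1.3 equiv), EDC·HCl (1.5 equiv), DMAP (0.3 equiv), CH2Cl2, 0 °C → rt, Ar, dark
Reagents that add atoms: none
Why: Steglich esterification, in which carbodiimide activation of the acid and DMAP-catalysed acyl transfer acylate the unhindered secondary alcohol without breaking the C3–O bond, so the configuration is retained and neither the Z-alkene of the acid nor the polyene is affected.

Compound list
1 | ethyl 3-methylbut-2-enoate | CCOC(=O)C=C(C)C | starting material
2 | ethyl (2Z)-3-methyl-5-oxopent-2-enoate (with its E isomer and enol form) | CCOC(=O)/C=C(C)\CC=O | intermediate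
3 | 4-methyl-2H-pyran-2-one | CC1=CC(=O)OC=C1 | intermediate
4 | 2-methylpropene (isobutene) | CC(C)=C | starting material
5 | (1S,4R)-5,8,8-trimethyl-2-oxabicyclo[2.2.2]oct-5-en-3-one | O1[C@@H]2C=C(C)[C@H](C1=O)C(C)(C)C2 | intermediate
6 | methyl (1R,4S)-4-hydroxy-2,6,6-trimethylcyclohex-2-ene-1-carboxylate (first-formed cis isomer, epimerises at C1) | O[C@@H]1C=C(C)[C@H](C(=O)OC)C(C)(C)C1 | intermediate (not isolated)
7 | methyl (4R)-4-hydroxy-2,6,6-trimethylcyclohex-1-ene-1-carboxylate | O[C@@H]1CC(C)=C(C(=O)OC)C(C)(C)C1 | intermediate
8 | (1R)-4-(hydroxymethyl)-3,5,5-trimethylcyclohex-3-en-1-ol | O[C@@H]1CC(C)=C(CO)C(C)(C)C1 | intermediate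
9 | {[(4R)-4-hydroxy-2,6,6-trimethylcyclohex-1-en-1-yl]methyl}triphenylphosphonium bromide | O[C@@H]1CC(C)=C(C[P+](c2ccccc2)(c2ccccc2)c2ccccc2)C(C)(C)C1.[Br-] | intermediate
10 | β-apo-8'-carotenal (all-E) | O=C/C(C)=C/C=C/C(C)=C/C=C/C=C(C)/C=C/C=C(C)/C=C/C1=C(C)CCCC1(C)C | starting material
11 | {[(4R)-4-hydroxy-2,6,6-trimethylcyclohex-1-en-1-yl]methylidene}triphenyl-λ5-phosphane (ylide) | O[C@@H]1CC(C)=C(C=P(c2ccccc2)(c2ccccc2)c2ccccc2)C(C)(C)C1 | intermediate (not isolated)
12 | (3R,7Z)-β,β-caroten-3-ol (7Z isomer of 13) | O[C@@H]1CC(C)=C(\C=C/C(C)=C/C=C/C(C)=C/C=C/C=C(C)/C=C/C=C(C)/C=C/C2=C(C)CCCC2(C)C)C(C)(C)C1 | intermediate (not isolated)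
13 | (3R)-β-cryptoxanthin, (3R,all-E)-β,β-caroten-3-ol | O[C@@H]1CC(C)=C(/C=C/C(C)=C/C=C/C(C)=C/C=C/C=C(C)/C=C/C=C(C)/C=C/C2=C(C)CCCC2(C)C)C(C)(C)C1 | intermediate
14 | oleic acid, (9Z)-octadec-9-enoic acid | CCCCCCCC/C=C\CCCCCCCC(=O)O | starting material
15 | (3R)-β,β-caroten-3-yl (9Z)-octadec-9-enoate (β-cryptoxanthin oleate) | CCCCCCCC/C=C\CCCCCCCC(=O)O[C@@H]1CC(C)=C(/C=C/C(C)=C/C=C/C(C)=C/C=C/C=C(C)/C=C/C=C(C)/C=C/C2=C(C)CCCC2(C)C)C(C)(C)C1 | target

Total step count: 8
Longest linear sequence: 8 steps (1 → 2 → 3 → 5 → 7 → 8 → 9 → 13 → 15)

Steps most likely to fail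

1. Step 3 (bears the label "Proposed new method:").
- What may go wrong: the bound pyranone may be too weak an electrophile for a non-activated alkene, and isobutene may be consumed by cationic oligomerisation. A stepwise pathway may end in proton loss (ene-type outcome) instead of ring closure. Face discrimination may be poor with one-point binding, and the Lewis acid may ionise the adduct and trigger loss of CO2.
- Fallback (known chemistry): it replaces the ring construction, so it sets out from no numbered compound; it starts from commercial mesityl oxide and ethyl acetoacetate and comes back to the route at compound 8. ZnCl2-mediated Michael addition and aldol condensation (heptane, reflux, water removal) gives racemic ethyl 2,6,6-trimethyl-4-oxocyclohex-2-ene-1-carboxylate F1, which already holds C1–C7 with the right substituents. CBS reduction of the enone carbonyl ((R)-methyl-CBS oxazaborolidine, BH3·SMe2, THF, −20 °C; antipode confirmed by correlation) sets the carbinol centre and gives ethyl (4S)-4-hydroxy-2,6,6-trimethylcyclohex-2-ene-1-carboxylate F2 as epimers at the ester carbon. NaOEt in EtOH moves the alkene into conjugation and removes that second centre, giving ethyl (4R)-4-hydroxy-2,6,6-trimethylcyclohex-1-ene-1-carboxylate F3. LiAlH4 reduction as in step 5 then gives diol 8.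

2. Step 4.
- What may go wrong: incomplete migration of the alkene, because the conjugated ester is twisted out of plane by its flanking methyl groups and may be only modestly favoured at equilibrium; and dehydration through the same dienolate, with loss of the C3 oxygen.
- Fallback: it sets out from lactone 5 and comes back at diol 8, bypassing 7. DIBAL-H (CH2Cl2, −78 °C) reduces the lactone to (1S,4R)-5,8,8-trimethyl-2-oxabicyclo[2.2.2]oct-5-en-3-ol F4. The open hydroxy-aldehyde form of this lactol is isomerised with DBU (CH2Cl2, rt) to (4R)-4-hydroxy-2,6,6-trimethylcyclohex-1-ene-1-carbaldehyde F5; an aldehyde is deprotonated more easily and gains more from conjugation than the ester. NaBH4 (MeOH, 0 °C) then gives 8.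

3. Step 7.
- What may go wrong: slow addition of the ylide, whose carbon is flanked by the C1 gem-dimethyl and C5 methyl groups, with competing ylide hydrolysis; and incomplete Z-to-E equilibration or build-up of other Z isomers of the polyene.
- Fallback: it sets out from diol 8 and comes back at compound 13. Mitsunobu thioetherification of the primary allylic alcohol (1-phenyl-1H-tetrazole-5-thiol, PPh3, DIAD, THF, 0 °C) gives (1R)-3,5,5-trimethyl-4-{[(1-phenyl-1H-tetrazol-5-yl)sulfanyl]methyl}cyclohex-3-en-1-ol F6. Silylation (TBSCl, imidazole, DMF) gives its tert-butyldimethylsilyl ether F7. Oxidation (H2O2, (NH4)6Mo7O24·4H2O cat., EtOH) gives the tetrazolyl sulfone F8. Julia–Kocienski olefination with 10 (KHMDS, THF, −78 °C → rt; then I2 cat., daylight) gives (3R)-β-cryptoxanthin tert-butyldimethylsilyl ether F9. TBAF (THF, rt) releases 13.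

Further compounds
F1 | step 3 | ethyl 2,6,6-trimethyl-4-oxocyclohex-2-ene-1-carboxylate (racemic) | CCOC(=O)C1C(C)=CC(=O)CC1(C)C
F2 | step 3 | ethyl (4S)-4-hydroxy-2,6,6-trimethylcyclohex-2-ene-1-carboxylate (epimers at C1) | O[C@@H]1C=C(C)C(C(=O)OCC)C(C)(C)C1
F3 | step 3 | ethyl (4R)-4-hydroxy-2,6,6-trimethylcyclohex-1-ene-1-carboxylate | O[C@@H]1CC(C)=C(C(=O)OCC)C(C)(C)C1
F4 | step 4 | (1S,4R)-5,8,8-trimethyl-2-oxabicyclo[2.2.2]oct-5-en-3-ol (lactol, both anomers) | O1[C@@H]2C=C(C)[C@H](C1O)C(C)(C)C2
F5 | step 4 | (4R)-4-hydroxy-2,6,6-trimethylcyclohex-1-ene-1-carbaldehyde | O[C@@H]1CC(C)=C(C=O)C(C)(C)C1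
F6 | step 7 | (1R)-3,5,5-trimethyl-4-{[(1-phenyl-1H-tetrazol-5-yl)sulfanyl]methyl}cyclohex-3-en-1-ol | O[C@@H]1CC(C)=C(CSc2nnnn2-c2ccccc2)C(C)(C)C1
F7 | step 7 | 5-({[(4R)-4-{[tert-butyl(dimethyl)silyl]oxy}-2,6,6-trimethylcyclohex-1-en-1-yl]methyl}sulfanyl)-1-phenyl-1H-tetrazole | CC(C)(C)[Si](C)(C)O[C@@H]1CC(C)=C(CSc2nnnn2-c2ccccc2)C(C)(C)C1
F8 | step 7 | 5-({[(4R)-4-{[tert-butyl(dimethyl)silyl]oxy}-2,6,6-trimethylcyclohex-1-en-1-yl]methyl}sulfonyl)-1-phenyl-1H-tetrazole | CC(C)(C)[Si](C)(C)O[C@@H]1CC(C)=C(CS(=O)(=O)c2nnnn2-c2ccccc2)C(C)(C)C1
F9 | step 7 | (3R)-β-cryptoxanthin tert-butyldimethylsilyl ether | CC(C)(C)[Si](C)(C)O[C@@H]1CC(C)=C(/C=C/C(C)=C/C=C/C(C)=C/C=C/C=C(C)/C=C/C=C(C)/C=C/C2=C(C)CCCC2(C)C)C(C)(C)C1
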